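**Plan**

- Retrosynthesis, in order: (1) the six PMB–O bonds (five phenols and the C3 acid); (2) the acrylate Cα=Cβ bond (Horner–Wadsworth–Emmons), which separates a 4-formyl dihydrobenzofuran from the phosphonoacetate of methyl (R)-danshensuate; (3) the C3a–C3 bond of the dihydrofuran ring; (4) the O1–C2 enol ether bond (phenol plus arylpropiolate).
- Forward: 3,4-dihydroxybenzaldehyde supplies both aryl units of the core (a mono-protected phenol and an arylpropiolate). Their oxa-Michael union gives a Z β-aryloxyacrylate, an imine-directed rhodium C–H activation closes the dihydrofuran ring, the side chain is joined by olefination, and one acidolysis unveils the target.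
- Enabling feature: on the benzene ring of the core (ring A, C3a to C7a) the C3a–H bond lies between C4 and C7a. The formyl carbon on C4 (the later acrylate β-carbon) can carry a directing imine nitrogen, and O1 on C7a carries the C2=C3 enol ether, so metalation at C3a puts the alkene of the future ring B (O1, C2, C3, C3a, C7a) within reach.
- Stereochemistry: C2 comes from auxiliary-controlled syn hydroarylation ((R)-1-aminoindane on the imine nitrogen). C3 is set by base equilibration to the 2,3-trans isomer. The lactate centre (R) comes from natural danshensu, and the E alkene from the olefination. The PMB ester at C3 is orthogonal to the lactate methyl ester.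

Key step: step 7

Abbreviations: PMB = 4-methoxybenzyl; OPMB = 4-methoxybenzyloxy; coe = cyclooctene; FcPCy2 = (C5H5)Fe(C5H4PCy2).

Assumption: the (R)-configured 1-aminoindane auxiliary is taken to favour hydride delivery that gives (2S); if the sense of induction proves opposite, (S)-1-aminoindane is used in the same sequence.

**Route**

Step 1
Reactants: 1 3,4-dihydroxybenzaldehyde; 2 4-methoxybenzyl chloride
Product: 3 3-hydroxy-4-(4-methoxybenzyloxy)benzaldehyde
Conditions: 2 (1.0 equiv), NaHCO3, NaI (cat.), DMF, 40 °C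
Reagents that add atoms: 4-methoxybenzyl chloride (2), COc1ccc(CCl)cc1
Why: The 4-OH, para to the formyl group, is the more acidic phenol, so the weak base forms only that phenoxide and the Williamson etherification should be selective for O-4.

Step 2
Reactants: 1 3,4-dihydroxybenzaldehyde; 2 4-methoxybenzyl chloride
Product: 4 3,4-bis(4-methoxybenzyloxy)benzaldehyde
Conditions: 2 (2.3 equiv), K2CO3, n-Bu4NI (cat.), DMF, 60 °C
Reagents that add atoms: 4-methoxybenzyl chloride (2), COc1ccc(CCl)cc1
Why: Exhaustive Williamson etherification of both phenols under carbonate base.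

Step 3
Reactants: 4 3,4-bis(4-methoxybenzyloxy)benzaldehyde
Product: 5 4-(2,2-dibromoethenyl)-1,2-bis(4-methoxybenzyloxy)benzene
Conditions: CBr4, PPh3, Zn dust, CH2Cl2, rt
Reagents that add atoms: carbon tetrabromide, BrC(Br)(Br)Br
Why: Ramirez dibromoolefination (first stage of the Corey–Fuchs sequence) of an aromatic aldehyde; zinc as reductant keeps the medium free of acidic phosphorus bromides, so the PMB ethers should survive.

Step 4
Reactants: 5 4-(2,2-dibromoethenyl)-1,2-bis(4-methoxybenzyloxy)benzene; 2 4-methoxybenzyl chloride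
Product: 8 4-methoxybenzyl 3-[3,4-bis(4-methoxybenzyloxy)phenyl]prop-2-ynoate, via lithium arylacetylide 6 (not isolated), via lithium arylpropiolate 7 (not isolated)
Conditions: n-BuLi (2.1 equiv), THF, −78 to 0 °C; CO2, −78 °C to rt; then 2, NaI (cat.), DMF, 40 °C
Reagents that add atoms: carbon dioxide, O=C=O; 4-methoxybenzyl chloride (2), COc1ccc(CCl)cc1
Why: Second stage of the Corey–Fuchs reaction (lithium–bromine exchange, elimination and deprotonation) gives the lithium acetylide, which is carboxylated by CO2, and the carboxylate is O-alkylated in the same flask.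

Step 5
Reactants: 3 3-hydroxy-4-(4-methoxybenzyloxy)benzaldehyde; 8 4-methoxybenzyl 3-[3,4-bis(4-methoxybenzyloxy)phenyl]prop-2-ynoate
Product: 9 4-methoxybenzyl (Z)-3-[3,4-bis(4-methoxybenzyloxy)phenyl]-3-[5-formyl-2-(4-methoxybenzyloxy)phenoxy]prop-2-enoate
Conditions: K2CO3 (cat.), DMF, 60 °C
Reagents that add atoms: none
Why: Base-catalysed oxa-Michael addition of the phenoxide to the β-carbon of the alkynoate with anti protonation should give the Z enol ether (aryloxy cis to the ester), which is also the less congested isomer.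

Step 6
Reactants: 9 the Z β-aryloxyacrylate aldehyde; 10 (R)-1-aminoindane
Product: 11 4-methoxybenzyl (Z)-3-[3,4-bis(4-methoxybenzyloxy)phenyl]-3-[5-{(E)-[(1R)-indan-1-ylimino]methyl}-2-(4-methoxybenzyloxy)phenoxy]prop-2-enoate
Conditions: 10 (1.0 equiv), 4 Å molecular sieves, toluene, rt
Reagents that add atoms: (R)-1-aminoindane (10), N[C@@H]1CCc2ccccc21
Why: Condensation of the aromatic aldehyde with the primary amine to the E aldimine should be much faster than conjugate addition to the hindered, donor-substituted β-carbon of the enol ether.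

Step 7
Reactants: 11 the (R)-indanyl aldimine of the Z β-aryloxyacrylate
Product: 13 4-methoxybenzyl (2S,3R)-2-[3,4-bis(4-methoxybenzyloxy)phenyl]-4-formyl-7-(4-methoxybenzyloxy)-2,3-dihydro-1-benzofuran-3-carboxylate (2,3-cis), via cyclised imine 12 (not isolated)
Conditions: [RhCl(coe)2]2 (10 mol %), FcPCy2 (30 mol %), toluene, 75 °C; then 1 M aq. HCl, THF, 0 °C
Reagents that add atoms: water, O
Why: The imine nitrogen binds monovalent rhodium and delivers it by oxidative addition into the flanked C3a–H bond; the Z enol ether then inserts into the Rh–H bond of the resulting trivalent rhodium aryl hydride with hydride going to C2 and rhodium to C3 (alpha to the ester), and C–C reductive elimination from the six-membered rhodacycle forms the C3a–C3 bond and returns monovalent rhodium. The closest known reaction type is the imine-directed, rhodium-catalysed intramolecular hydroarylation of tethered alkenes (a Murai-type chelation-assisted C–H alkylation) run with a chiral amine auxiliary on nitrogen, a reaction type established for 2,3-disubstituted dihydrobenzofurans from aryl enol ethers. Ring B closes in a formally 5-endo-trig mode, which is open here because the ring bond is made by reductive elimination at the metal and not by direct attack on the alkene. C2 and C3 arise together by suprafacial addition of H and C3a across the Z alkene, which gives the 2,3-cis relationship, and the absolute configuration at C2 is fixed in the hydride insertion by the (R)-indanyl group on the coordinated nitrogen, which differentiates the two alkene faces. The step needs site selectivity between the two C–H bonds ortho to the imine and face selectivity at the alkene: C–H metalation is reversible and only rhodium at C3a can reach the tethered alkene, while the auxiliary supplies the face selectivity and any minor enantiomer is removed later as a diastereomer after union with enantiopure 19. Cold dilute aqueous acid then hydrolyses the cyclised imine to the aldehyde and releases the auxiliary without cleaving the PMB ethers.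

Step 8
Reactants: 13 the 2,3-cis aldehyde
Product: 14 4-methoxybenzyl (2S,3S)-2-[3,4-bis(4-methoxybenzyloxy)phenyl]-4-formyl-7-(4-methoxybenzyloxy)-2,3-dihydro-1-benzofuran-3-carboxylate (2,3-trans)
Conditions: DBU (0.2 equiv), toluene, rt
Reagents that add atoms: none
Why: Epimerisation at C3 (alpha to the ester and benzylic) through the ester enolate should give the thermodynamically favoured trans isomer, while the C2–O1 bond lies in the ring plane, orthogonal to the enolate π system, so β-elimination (the reverse of a 5-endo-trig closure) is slow and C2 keeps its configuration.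

Step 9
Reactants: 15 sodium (2R)-3-(3,4-dihydroxyphenyl)-2-hydroxypropanoate (sodium danshensu)
Product: 16 methyl (2R)-3-(3,4-dihydroxyphenyl)-2-hydroxypropanoate
Conditions: HCl (1.25 M in MeOH), rt
Reagents that add atoms: methanol, CO
Why: Fischer esterification; no bond to the stereocentre is broken.

Step 10
Reactants: 16 methyl (2R)-3-(3,4-dihydroxyphenyl)-2-hydroxypropanoate; 2 4-methoxybenzyl chloride
Product: 17 methyl (2R)-3-[3,4-bis(4-methoxybenzyloxy)phenyl]-2-hydroxypropanoate
Conditions: 2 (2.1 equiv), K2CO3, n-Bu4NI (cat.), DMF, rt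
Reagents that add atoms: 4-methoxybenzyl chloride (2), COc1ccc(CCl)cc1
Why: Williamson etherification under carbonate base is selective for the two acidic phenols over the secondary alcohol and too mild to enolise the α-hydroxy ester.

Step 11
Reactants: 17 the bis-PMB methyl danshensuate; 18 2-(diethoxyphosphoryl)acetic acid
Product: 19 methyl (2R)-3-[3,4-bis(4-methoxybenzyloxy)phenyl]-2-{[2-(diethoxyphosphoryl)acetyl]oxy}propanoate
Conditions: DCC, DMAP (cat.), CH2Cl2, 0 °C to rt
Reagents that add atoms: 2-(diethoxyphosphoryl)acetic acid (18), CCOP(=O)(CC(=O)O)OCC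
Why: Steglich esterification acylates the secondary alcohol with retention, since the C–O bond at the stereocentre is not touched.

Step 12
Reactants: 14 the 2,3-trans aldehyde; 19 the phosphonoacetate of protected methyl danshensuate
Product: 20 the fully PMB-protected target: methyl (2R)-3-[3,4-bis(OPMB)phenyl]-2-{[(E)-3-{(2S,3S)-2-[3,4-bis(OPMB)phenyl]-7-OPMB-3-[(PMB-oxy)carbonyl]-2,3-dihydro-1-benzofuran-4-yl}prop-2-enoyl]oxy}propanoate
Conditions: LiCl, i-Pr2NEt, MeCN, rt
Reagents that add atoms: none
Why: Horner–Wadsworth–Emmons olefination under mild LiCl/amine conditions should give the E enoate, because the lithium-chelated phosphonoacetate is the only C–H acid deprotonated by the weak amine base, so the lactate centre is not enolised and C3 is already at its thermodynamic configuration.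

Step 13
Reactants: 20 the fully PMB-protected target
Product: 21 the target, methyl (2R)-3-(3,4-dihydroxyphenyl)-2-{[(E)-3-[(2S,3S)-3-carboxy-2-(3,4-dihydroxyphenyl)-7-hydroxy-2,3-dihydro-1-benzofuran-4-yl]prop-2-enoyl]oxy}propanoate
Conditions: TFA (10% v/v), pentamethylbenzene (excess), CH2Cl2, 0 °C
Reagents that add atoms: none
Why: Acidolysis of the five PMB aryl ethers and the PMB ester proceeds through the stabilised 4-methoxybenzyl cation, which pentamethylbenzene traps by Friedel–Crafts alkylation; the methyl ester, the enoate and the lactate ester are inert to cold dilute TFA, and ionisation at C2 is disfavoured by the adjacent carboxyl group.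

**Compound list**

1 | 3,4-dihydroxybenzaldehyde | O=Cc1ccc(O)c(O)c1 | starting material
2 | 4-methoxybenzyl chloride | COc1ccc(CCl)cc1 | starting material
3 | 3-hydroxy-4-(4-methoxybenzyloxy)benzaldehyde | O=Cc1ccc(OCc2ccc(OC)cc2)c(O)c1 | intermediate
4 | 3,4-bis(4-methoxybenzyloxy)benzaldehyde | O=Cc1ccc(OCc2ccc(OC)cc2)c(OCc2ccc(OC)cc2)c1 | intermediate
5 | 4-(2,2-dibromoethenyl)-1,2-bis(4-methoxybenzyloxy)benzene | BrC(Br)=Cc1ccc(OCc2ccc(OC)cc2)c(OCc2ccc(OC)cc2)c1 | intermediate
6 | lithium [3,4-bis(4-methoxybenzyloxy)phenyl]acetylide | [Li+].[C-]#Cc1ccc(OCc2ccc(OC)cc2)c(OCc2ccc(OC)cc2)c1 | intermediate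
7 | lithium 3-[3,4-bis(4-methoxybenzyloxy)phenyl]prop-2-ynoate | [Li+].[O-]C(=O)C#Cc1ccc(OCc2ccc(OC)cc2)c(OCc2ccc(OC)cc2)c1 | intermediate
8 | 4-methoxybenzyl 3-[3,4-bis(4-methoxybenzyloxy)phenyl]prop-2-ynoate | COc1ccc(COC(=O)C#Cc2ccc(OCc3ccc(OC)cc3)c(OCc3ccc(OC)cc3)c2)cc1 | intermediate
9 | 4-methoxybenzyl (Z)-3-[3,4-bis(4-methoxybenzyloxy)phenyl]-3-[5-formyl-2-(4-methoxybenzyloxy)phenoxy]prop-2-enoate | O=Cc1ccc(OCc2ccc(OC)cc2)c(O/C(=C\C(=O)OCc2ccc(OC)cc2)c2ccc(OCc3ccc(OC)cc3)c(OCc3ccc(OC)cc3)c2)c1 | intermediate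
10 | (R)-1-aminoindane | N[C@@H]1CCc2ccccc21 | starting material
11 | (E)-aldimine of 9 with (R)-1-aminoindane | [C@H]1(CCc2ccccc21)/N=C/c1ccc(OCc2ccc(OC)cc2)c(O/C(=C\C(=O)OCc2ccc(OC)cc2)c2ccc(OCc3ccc(OC)cc3)c(OCc3ccc(OC)cc3)c2)c1 | intermediate
12 | (R)-indanyl aldimine of the (2S,3R)-cis dihydrobenzofuran 13 | [C@H]1(CCc2ccccc21)/N=C/c1ccc(OCc3ccc(OC)cc3)c2c1[C@@H](C(=O)OCc1ccc(OC)cc1)[C@@H](c1ccc(OCc3ccc(OC)cc3)c(OCc3ccc(OC)cc3)c1)O2 | intermediate
13 | 4-methoxybenzyl (2S,3R)-2-[3,4-bis(4-methoxybenzyloxy)phenyl]-4-formyl-7-(4-methoxybenzyloxy)-2,3-dihydro-1-benzofuran-3-carboxylate (cis) | O=Cc1ccc(OCc3ccc(OC)cc3)c2c1[C@@H](C(=O)OCc1ccc(OC)cc1)[C@@H](c1ccc(OCc3ccc(OC)cc3)c(OCc3ccc(OC)cc3)c1)O2 | intermediate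
14 | 4-methoxybenzyl (2S,3S)-2-[3,4-bis(4-methoxybenzyloxy)phenyl]-4-formyl-7-(4-methoxybenzyloxy)-2,3-dihydro-1-benzofuran-3-carboxylate (trans) | O=Cc1ccc(OCc3ccc(OC)cc3)c2c1[C@H](C(=O)OCc1ccc(OC)cc1)[C@@H](c1ccc(OCc3ccc(OC)cc3)c(OCc3ccc(OC)cc3)c1)O2 | intermediate
15 | sodium (2R)-3-(3,4-dihydroxyphenyl)-2-hydroxypropanoate (sodium danshensu) | [Na+].[O-]C(=O)[C@@H](Cc1ccc(O)c(O)c1)O | starting material
16 | methyl (2R)-3-(3,4-dihydroxyphenyl)-2-hydroxypropanoate | COC(=O)[C@@H](Cc1ccc(O)c(O)c1)O | intermediate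
17 | methyl (2R)-3-[3,4-bis(4-methoxybenzyloxy)phenyl]-2-hydroxypropanoate | COC(=O)[C@@H](Cc1ccc(OCc2ccc(OC)cc2)c(OCc2ccc(OC)cc2)c1)O | intermediate
18 | 2-(diethoxyphosphoryl)acetic acid | CCOP(=O)(CC(=O)O)OCC | starting material
19 | methyl (2R)-3-[3,4-bis(4-methoxybenzyloxy)phenyl]-2-{[2-(diethoxyphosphoryl)acetyl]oxy}propanoate | COC(=O)[C@@H](Cc1ccc(OCc2ccc(OC)cc2)c(OCc2ccc(OC)cc2)c1)OC(=O)CP(=O)(OCC)OCC | intermediate
20 | fully PMB-protected target (five PMB ethers, PMB ester at C3, E enoate, 2S,3S, lactate R) | COC(=O)[C@@H](Cc1ccc(OCc2ccc(OC)cc2)c(OCc2ccc(OC)cc2)c1)OC(=O)/C=C/c1ccc(OCc3ccc(OC)cc3)c2c1[C@H](C(=O)OCc1ccc(OC)cc1)[C@@H](c1ccc(OCc3ccc(OC)cc3)c(OCc3ccc(OC)cc3)c1)O2 | intermediate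
21 | methyl (2R)-3-(3,4-dihydroxyphenyl)-2-{[(E)-3-[(2S,3S)-3-carboxy-2-(3,4-dihydroxyphenyl)-7-hydroxy-2,3-dihydro-1-benzofuran-4-yl]prop-2-enoyl]oxy}propanoate | COC(=O)[C@@H](Cc1ccc(O)c(O)c1)OC(=O)/C=C/c1ccc(O)c2c1[C@H](C(=O)O)[C@@H](c1ccc(O)c(O)c1)O2 | target

**Step count and risks**

Total steps: 13. Longest linear sequence: 9 steps (steps 2, 3, 4, 5, 6, 7, 8, 12 and 13, from compound 1).

Steps most likely to fail:

1. Step 7. The remote indanyl group may discriminate the two alkene faces poorly during hydride insertion, which would erode the enantiopurity at C2. Fallback, from 9 back to 20: 9 is condensed with benzylamine to the achiral N-benzyl aldimine F1. The same [RhCl(coe)2]2/FcPCy2 hydroarylation, now without stereochemical bias, gives the cis-cyclised N-benzyl imine F2 together with its enantiomer F3. Acid hydrolysis gives 13 together with its enantiomer, the (2R,3S)-cis aldehyde F4. DBU equilibration gives 14 together with its enantiomer, the (2R,3R)-trans aldehyde F5. Olefination of this racemate with enantiopure 19 under the conditions of step 12 gives 20 and its (2R,3R)-dihydrobenzofuran diastereomer F6. These differ in physical properties and should be separable by chromatography or crystallisation; 20 then continues to step 13. Absolute control thus moves from auxiliary induction to resolution by the enantiopure lactate fragment.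

2. Step 13. Acid may ionise the C2–O1 bond of the electron-rich 2-aryl dihydrobenzofuran (ring opening or loss of configuration), and 4-methoxybenzyl cations may alkylate the liberated catechol rings. Fallback, from 14 and 17 back to 21, with all protecting groups removed before the alkene exists: hydrogenolysis of 14 (H2, Pd/C, EtOAc, rt) gives (2S,3S)-2-(3,4-dihydroxyphenyl)-4-formyl-7-hydroxy-2,3-dihydro-1-benzofuran-3-carboxylic acid F7. Alcohol 17 is heated with Meldrum's acid (toluene, 90 °C) to give the PMB-protected malonic half ester F8, which is hydrogenolysed (H2, Pd/C, EtOAc) to the free catechol malonic half ester F9. Knoevenagel–Doebner condensation of F7 with F9 (pyridine, piperidine (cat.), 50 °C) with loss of CO2 forms the E enoate and gives 21 directly.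

3. Step 5. Conjugate addition to the donor-substituted alkynoate may be sluggish, and the forcing base needed may allow reversible addition and loss of geometric control. Fallback, from 8 back to 9: anti hydroiodination of 8 (LiI, AcOH, MeCN, 70 °C) gives the 4-methoxybenzyl (Z)-3-iodo-3-arylacrylate F10. Copper-catalysed vinylic C–O coupling with phenol 3 (CuI, N,N-dimethylglycine, Cs2CO3, dioxane, 60 °C) proceeds with retention of alkene geometry and gives 9.

**Further compounds**

F1 | step 7 | (E)-N-benzyl aldimine of 9 | C(c1ccccc1)/N=C/c1ccc(OCc2ccc(OC)cc2)c(O/C(=C\C(=O)OCc2ccc(OC)cc2)c2ccc(OCc3ccc(OC)cc3)c(OCc3ccc(OC)cc3)c2)c1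
F2 | step 7 | N-benzyl aldimine of the (2S,3R)-cis dihydrobenzofuran | C(c1ccccc1)/N=C/c1ccc(OCc3ccc(OC)cc3)c2c1[C@@H](C(=O)OCc1ccc(OC)cc1)[C@@H](c1ccc(OCc3ccc(OC)cc3)c(OCc3ccc(OC)cc3)c1)O2
F3 | step 7 | N-benzyl aldimine of the (2R,3S)-cis dihydrobenzofuran | C(c1ccccc1)/N=C/c1ccc(OCc3ccc(OC)cc3)c2c1[C@H](C(=O)OCc1ccc(OC)cc1)[C@H](c1ccc(OCc3ccc(OC)cc3)c(OCc3ccc(OC)cc3)c1)O2
F4 | step 7 | 4-methoxybenzyl (2R,3S)-2-[3,4-bis(4-methoxybenzyloxy)phenyl]-4-formyl-7-(4-methoxybenzyloxy)-2,3-dihydro-1-benzofuran-3-carboxylate (enantiomer of 13) | O=Cc1ccc(OCc3ccc(OC)cc3)c2c1[C@H](C(=O)OCc1ccc(OC)cc1)[C@H](c1ccc(OCc3ccc(OC)cc3)c(OCc3ccc(OC)cc3)c1)O2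
F5 | step 7 | 4-methoxybenzyl (2R,3R)-2-[3,4-bis(4-methoxybenzyloxy)phenyl]-4-formyl-7-(4-methoxybenzyloxy)-2,3-dihydro-1-benzofuran-3-carboxylate (enantiomer of 14) | O=Cc1ccc(OCc3ccc(OC)cc3)c2c1[C@@H](C(=O)OCc1ccc(OC)cc1)[C@H](c1ccc(OCc3ccc(OC)cc3)c(OCc3ccc(OC)cc3)c1)O2
F6 | step 7 | (2R,3R)-dihydrobenzofuran diastereomer of 20 | COC(=O)[C@@H](Cc1ccc(OCc2ccc(OC)cc2)c(OCc2ccc(OC)cc2)c1)OC(=O)/C=C/c1ccc(OCc3ccc(OC)cc3)c2c1[C@@H](C(=O)OCc1ccc(OC)cc1)[C@H](c1ccc(OCc3ccc(OC)cc3)c(OCc3ccc(OC)cc3)c1)O2
F7 | step 13 | (2S,3S)-2-(3,4-dihydroxyphenyl)-4-formyl-7-hydroxy-2,3-dihydro-1-benzofuran-3-carboxylic acid | O=Cc1ccc(O)c2c1[C@H](C(=O)O)[C@@H](c1ccc(O)c(O)c1)O2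
F8 | step 13 | 3-{[(2R)-3-[3,4-bis(4-methoxybenzyloxy)phenyl]-1-methoxy-1-oxopropan-2-yl]oxy}-3-oxopropanoic acid | COC(=O)[C@@H](Cc1ccc(OCc2ccc(OC)cc2)c(OCc2ccc(OC)cc2)c1)OC(=O)CC(=O)O
F9 | step 13 | 3-{[(2R)-3-(3,4-dihydroxyphenyl)-1-methoxy-1-oxopropan-2-yl]oxy}-3-oxopropanoic acid | COC(=O)[C@@H](Cc1ccc(O)c(O)c1)OC(=O)CC(=O)O
F10 | step 5 | 4-methoxybenzyl (Z)-3-iodo-3-[3,4-bis(4-methoxybenzyloxy)phenyl]prop-2-enoate | COc1ccc(COC(=O)/C=C(\I)c2ccc(OCc3ccc(OC)cc3)c(OCc3ccc(OC)cc3)c2)cc1
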